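## The problem

Numbering used throughout: pyranone O1, C2–C6; side chain C7–C15 counted outward from the ring.

The target 22 is a 4-methoxy-3-methyl-2-pyranone whose C6 carries a nine-carbon chain with four stereocentres (7S, 8S, 11R, 14R) and two E-configured trisubstituted alkenes (C9=C10, C12=C13). The heterocycle is the only ring, so the work lies in building the chain and closing the pyranone late. C7 and C8 are neighbours and can be related by substrate control. C8 and C11 stand 1,4 across the C9=C10 alkene, beyond ordinary 1,2- or 1,3-induction, and C14 is isolated and needs a reagent-controlled step. C11 is doubly allylic: it can epimerise, or the alkenes can move into conjugation, whenever C12 is a carbonyl group under basic or hot conditions; C8 would behave likewise next to a C7 ketone. The pyranone is an electrophilic vinylogous lactone that does not survive hydride or organometallic reagents, and the C14 allylic and C7 secondary alcohols call for a mild final deprotection. The enabling feature is that the methyl-bearing carbons C8 and C11 flank the E-C9=C10 alkene while C11–C12 can be read as the α-carbon and carbonyl carbon of a β-lactone whose ring oxygen sits on C10. With the alkene placed at C8=C9, allylic displacement by a methyl nucleophile at C8 shifts the double bond to C9=C10, passes the configuration of C10 on to C8 and releases C12 as a carboxylic acid. C7 with its oxygen, and C6, map onto glyceraldehyde acetonide, whose terminal carbon can later become ring carbon C6.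

## Retrosynthesis

**22 ⇒ 21 ⇒ 20.** The two O–Si bonds and the O–CH3 bond are cut first. Triethylsilyl ethers at O7 and O14 come off under buffered fluoride, which leaves the pyranone and the allylic alcohol alone. The methyl ether is traced to the 4-hydroxy-2-pyranone 20 because ring closure delivers that tautomer directly. The forward methylation has to go to O4 and not to the C2 carbonyl oxygen.

**20 ⇒ 19 ⇒ 18 ⇒ 15 + 16 (through 17).** The ring is opened at O1–C2 (lactonisation of the 3,5-diketo ester 19) and then at C5–C6 (aldol addition of dianion 17 of keto ester 16 to aldehyde 15, followed by oxidation of 18). Cutting C5–C6 is preferred to cuts that add a three-carbon acyl unit to a methyl ketone, because it needs only an aldehyde at C6, exactly what the glyceraldehyde terminus offers, and forms the C–C bond at low temperature without acid. Five ring carbons with their substituents are removed in one cut. The forward sequence must add at the γ-carbon of the keto ester and must close the ring without enolising towards C7.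

**15 ⇒ 14 ⇒ 13 ⇒ 12.** No skeletal bond is cut. The C6 aldehyde with O7 and O14 silylated goes back to the tris(triethylsilyl) ether 14, the triol 13 and the acetonide 12. Silylating all three hydroxyl groups at once and oxidising the primary silyl ether directly avoids separate protection of O14 and a separate unmasking of O6.

**12 ⇒ 11 ⇒ 9 + 10.** The C14–H bond (reagent-controlled ketone reduction) and the C12=C13 alkene (Wittig olefination with keto ylide 10) are cut. C14 is too far from C11 for substrate control, so an oxazaborolidine-catalysed reduction of the enone 11, with the alkenyl group as the large substituent, is the natural choice. The aldehyde 9 is four carbons and one stereocentre simpler. The olefination must be E-selective and must not disturb C11.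

**9 ⇒ 8 ⇒ 7.** Redox adjustment of C12 only. The acid is reduced fully and re-oxidised so that the α-stereocentre C11 never sits next to an activated acyl group.

**7 ⇒ 6 (key disconnection).** The C8–CH3 bond is cut, and the C10–O bond of a β-lactone is restored with the alkene moved back to C8=C9. Against setting C8 and C11 by two independent reactions, this cut lets one stereocentre (C10) write the other (C8) by a stereospecific anti SN2' displacement. The product appears with the E-alkene, with C11 intact and with C12 already differentiated as an acid. The forward reaction has to be SN2' rather than SN2 or acyl attack, anti, and E-selective.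

**6 ⇒ 3 + 4 (through 5).** The four-membered ring is cut at C10–C11 and O–C12, a formal [2+2] of methylketene 5 (from propanoyl chloride 4) with enal 3 under alkaloid catalysis. One catalytic step sets the cis pair C10/C11. An auxiliary aldol route would need three steps to reach the same lactone.

**3 ⇒ 1 + 2.** The C8=C9 alkene is cut by Wittig olefination of (R)-glyceraldehyde acetonide 1 with formyl ylide 2. C7 comes from the chiral pool, and the E-geometry of C8=C9 is the second element, beside C10, that fixes the face of attack at C8.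

## Roads not taken

**Alternative 1: annulation of a methyl ketone enol ether with methylmalonyl dichloride.**
- Cut: C4–C5 and O1–C2 of the pyranone in one operation.
- Forward key step: the C5=C6 trimethylsilyl enol ether A1 of the fully elaborated chain attacks methylmalonyl dichloride A2 at carbon, and the enol oxygen then acylates to close the ring, giving the bis-silylated hydroxypyranone A3.
- Merits: two ring bonds in one step; the C3 methyl group and C4 oxygen arrive in a single reagent; no strongly basic dianion and no tricarbonyl intermediate.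
- Weak points: two equivalents of HCl are released beside an α-silyloxy ketone centre (C7), an allylic silyl ether (C14) and the skipped diene. A2 can also acylate at oxygen. A1 must be formed on the methyl side without touching C7–H.
- Comparison: this is an endgame variant only and leaves the chain problem open. From aldehyde 15 it needs methyl addition, oxidation, enol silylation and annulation, four steps against three (15 to 20) in the chosen plan. It is better in avoiding strong base. The chosen plan sets against this an acid-free C–C bond formation at −78 °C and a neutral-to-basic ring closure that the silyl ethers tolerate.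

**Alternative 2: asymmetric hydrovinylation to create C11.**
- Cut: C11–C12.
- Forward key step: diene A4 (C9=C10–C11=CH2) and ethylene A5 combine under CoCl2 with a chiral bisphosphine, activated by methylaluminoxane. Hydrogen goes to the terminal carbon and the vinyl group to C11, giving the skipped diene A6.
- Merits: C11 is set by a catalyst from a flat precursor with ethylene as the two-carbon unit; C8 and C11 are set independently, so any diastereomer is open.
- Weak points: the diene carries a trisubstituted internal alkene and a branched allylic centre (C8), so 1,2- against 1,4-addition and catalyst against substrate control are both uncertain. C7/C8 must first be made by a separate stereoselective step. The vinyl group of A6 must then become the E-trisubstituted C12=C13 alkene with the C14 carbinol. That requires cleaving a monosubstituted alkene beside the more electron-rich C9=C10, or a cross-metathesis to a trisubstituted alkene between two branched carbons.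
- Comparison: this road is more atom-economical at C11. The chosen plan answers with a stereospecific C10-to-C8 transfer in place of two independent selectivities, and with C12 emerging as a carboxylic acid that is distinguished from the alkenes at once.

**Alternative 3: enantioconvergent nickel alkenylation of a racemic pyranonyl bromo ketone.**
- Cut: C8–C9.
- Forward key step: the alkyne A8 is hydrozirconated with Cp2Zr(H)Cl to the alkenylzirconocene A9. A9 is coupled with the racemic α-bromo ketone A7 under NiCl2·glyme and a chiral bis(oxazoline), giving the (8S) C7 ketone A10 with the alkene geometry retained.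
- Merits: the most convergent of the four plans. The pyranone is made once on a small fragment, the electrophile is racemic, and the longest linear sequence would probably be shorter than the fifteen steps proposed here.
- Weak points: in A10 the C8 centre is α to a ketone and allylic, so epimerisation and alkene migration threaten before C7 is reduced. Precedent covers aryl alkyl ketones and mostly disubstituted alkenylzirconium reagents, not an electron-poor pyranonyl ketone or a trisubstituted alkenylmetal from an internal alkyne. C7 must then come from a diastereoselective reduction; the required 7,8-anti isomer corresponds to hydride attack anti to the alkenyl group, which is plausible. A8 needs C11 and C14 set by two further asymmetric steps.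
- Comparison: this road is better in convergence and probably in step count. The chosen plan sets against this that C7 comes from the chiral pool, that C8 is never next to a carbonyl group, and that every reaction type is established on its substrate class.

Key step: step 3

Assumption: O-trimethylsilylquinine is taken to be the pseudo-enantiomer that delivers the (3R,4R)-cis-lactone 6, by analogy with the sense of quinine-derived catalysts in methylketene reactions.

## Route

Step 1
Reactants: 1 (R)-2,2-dimethyl-1,3-dioxolane-4-carbaldehyde; 2 2-(triphenylphosphoranylidene)propanal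
Product: 3 (2E)-3-[(4S)-2,2-dimethyl-1,3-dioxolan-4-yl]-2-methylprop-2-enal
Conditions: toluene, 50 °C
Reagents that add atoms: none
Why: Wittig olefination with a formyl-stabilised ylide, which should give the E-enal under thermodynamic control of the oxaphosphetane; the α-alkoxy aldehyde 1 is far more electrophilic than the conjugated product, so a second olefination is not expected. C7 is untouched (its descriptor changes from R to S only through the priority rules).

Step 2
Reactants: 3 (2E)-3-[(4S)-2,2-dimethyl-1,3-dioxolan-4-yl]-2-methylprop-2-enal; 4 propanoyl chloride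
Product: 6 (3R,4R)-4-[(1E)-1-[(4S)-2,2-dimethyl-1,3-dioxolan-4-yl]prop-1-en-2-yl]-3-methyloxetan-2-one, via methylketene 5 (not isolated)
Conditions: O-trimethylsilylquinine (15 mol%), LiClO4, iPr2NEt, CH2Cl2/Et2O, −78 °C
Reagents that add atoms: none
Why: Alkaloid-catalysed acyl halide–aldehyde cyclocondensation: the quinuclidine nitrogen adds to ketene 5 to give a Z-acylammonium enolate, which adds to the lithium-activated aldehyde through a closed chair transition state and then closes the ring with release of the catalyst, giving the cis-lactone. The alkaloid shields one enolate face and so sets C11 (R) and with it C10 (R); the C7 centre lies three bonds from the carbonyl group and should not compete. The lactone is to be purified on base-washed silica and used promptly.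

Step 3
Reactants: 6 (3R,4R)-4-[(1E)-1-[(4S)-2,2-dimethyl-1,3-dioxolan-4-yl]prop-1-en-2-yl]-3-methyloxetan-2-one
Product: 7 (2R,3E,5S)-5-[(4S)-2,2-dimethyl-1,3-dioxolan-4-yl]-2,4-dimethylhex-3-enoic acid
Conditions: MeMgBr (1.5 equiv), CuBr·SMe2 (10 mol%), THF/Me2S, −78 → −40 °C; then cold 0.5 M HCl
Reagents that add atoms: methylmagnesium bromide, C[Mg]Br
Why: Anti-selective SN2' substitution of an allylic carboxylate by a methylcuprate; the closest known reaction type is the copper-mediated Grignard opening of β-alkenyl β-lactones to (E)-β,γ-unsaturated acids. The methylcuprate formed from MeMgBr and monovalent copper binds the C8=C9 alkene on the face opposite the C10–O bond, oxidative addition with departure of the carboxylate places trivalent copper on C8, and reductive elimination forms the C8–CH3 bond. No ring closes; the four-membered ring opens, and its strain makes the carboxylate a leaving group without activation. The new C8 centre is controlled by C10: in the reactive rotamer the C10–O bond is perpendicular to the alkene plane, C10–H lies in the plane towards C8–H and C11 points away from C8, so with the (10R) oxygen on one face the methyl group enters the other and C8 becomes S. The same rotamer becomes the E-C9=C10 alkene because C11 ends up trans to C8; the other rotamer would press ring carbon C11 against C8–H and lead to a Z-alkene with two branched allylic carbons cis. The C7 centre should reinforce this: with C7–H eclipsing the C9 methyl group (least 1,3-allylic strain) the C7–O bond lies on the face opposite the incoming methyl group. The step needs SN2' over direct SN2 at C10 and over acyl attack; copper catalysis at low temperature and the hindered secondary C10 favour the former, and the magnesium carboxylate formed is inert to further addition. C11 passes through untouched and C10 is spent as the controlling element.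

Step 4
Reactants: 7 (2R,3E,5S)-5-[(4S)-2,2-dimethyl-1,3-dioxolan-4-yl]-2,4-dimethylhex-3-enoic acid
Product: 8 (2R,3E,5S)-5-[(4S)-2,2-dimethyl-1,3-dioxolan-4-yl]-2,4-dimethylhex-3-en-1-ol
Conditions: LiAlH4, THF, 0 °C → rt; H2O/aq. NaOH work-up
Reagents that add atoms: none
Why: Hydride reduction of the carboxylate to the primary alcohol; the carboxylate salt is not α-deprotonated under these conditions, so C11 is preserved, and the acetonide and the alkene are inert.

Step 5
Reactants: 8 (2R,3E,5S)-5-[(4S)-2,2-dimethyl-1,3-dioxolan-4-yl]-2,4-dimethylhex-3-en-1-ol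
Product: 9 (2R,3E,5S)-5-[(4S)-2,2-dimethyl-1,3-dioxolan-4-yl]-2,4-dimethylhex-3-enal
Conditions: Dess–Martin periodinane, NaHCO3, CH2Cl2, 0 °C
Reagents that add atoms: none
Why: Dess–Martin oxidation under buffered, near-neutral conditions, chosen because the α-methyl-β,γ-unsaturated aldehyde is sensitive to base and acid; the crude aldehyde is taken directly into step 6.

Step 6
Reactants: 9 (2R,3E,5S)-5-[(4S)-2,2-dimethyl-1,3-dioxolan-4-yl]-2,4-dimethylhex-3-enal; 10 3-(triphenylphosphoranylidene)butan-2-one
Product: 11 (3E,5R,6E,8S)-8-[(4S)-2,2-dimethyl-1,3-dioxolan-4-yl]-3,5,7-trimethylnona-3,6-dien-2-one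
Conditions: toluene, 80 °C
Reagents that add atoms: none
Why: Wittig olefination with a keto-stabilised ylide, which should give the E-trisubstituted enone; the ylide is non-basic enough that C11 and the C9=C10 position should survive.

Step 7
Reactants: 11 (3E,5R,6E,8S)-8-[(4S)-2,2-dimethyl-1,3-dioxolan-4-yl]-3,5,7-trimethylnona-3,6-dien-2-one
Product: 12 (2R,3E,5R,6E,8S)-8-[(4S)-2,2-dimethyl-1,3-dioxolan-4-yl]-3,5,7-trimethylnona-3,6-dien-2-ol
Conditions: (S)-Me-CBS oxazaborolidine ((S)-1-methyl-3,3-diphenyltetrahydro-1H,3H-pyrrolo[1,2-c][1,3,2]oxazaborole, 0.3 equiv), catecholborane, toluene, −78 °C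
Reagents that add atoms: none
Why: Corey–Bakshi–Shibata reduction: the ketone binds the catalyst with the α-substituted alkenyl group as the large substituent and methyl as the small one, so the (S)-catalyst should deliver hydride to give the (14R)-alcohol, as with aryl methyl ketones. Catecholborane gives 1,2-reduction and does not hydroborate the alkenes at this temperature.

Step 8
Reactants: 12 (2R,3E,5R,6E,8S)-8-[(4S)-2,2-dimethyl-1,3-dioxolan-4-yl]-3,5,7-trimethylnona-3,6-dien-2-ol
Product: 13 (2S,3S,4E,6R,7E,9R)-3,4,6,8-tetramethyldeca-4,7-diene-1,2,9-triol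
Conditions: AcOH/H2O (4:1), 25 → 40 °C
Reagents that add atoms: none
Why: Acid-catalysed hydrolysis of a terminal isopropylidene acetal; the acid is weak enough that the secondary allylic alcohol, whose allyl cation would have two secondary termini, should not ionise.

Step 9
Reactants: 13 (2S,3S,4E,6R,7E,9R)-3,4,6,8-tetramethyldeca-4,7-diene-1,2,9-triol
Product: 14 (2S,3S,4E,6R,7E,9R)-3,4,6,8-tetramethyl-1,2,9-tris(triethylsilyloxy)deca-4,7-diene
Conditions: TESOTf, 2,6-lutidine, CH2Cl2, −78 → 0 °C
Reagents that add atoms: triethylsilyl trifluoromethanesulfonate, CC[Si](CC)(CC)OS(=O)(=O)C(F)(F)F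
Why: Exhaustive silylation with a silyl triflate, reactive enough for the hindered C7 hydroxyl group; one operation protects O7 and O14 and arms O6 for the next step.

Step 10
Reactants: 14 (2S,3S,4E,6R,7E,9R)-3,4,6,8-tetramethyl-1,2,9-tris(triethylsilyloxy)deca-4,7-diene
Product: 15 (2S,3S,4E,6R,7E,9R)-3,4,6,8-tetramethyl-2,9-bis(triethylsilyloxy)deca-4,7-dienal
Conditions: (COCl)2, DMSO, CH2Cl2, −78 → −30 °C; then Et3N, −78 → 0 °C
Reagents that add atoms: none
Why: Swern oxidation applied directly to a primary triethylsilyl ether: the chlorosulfonium reagent exchanges the unhindered primary silyl group for the alkoxysulfonium ion, which collapses to the aldehyde on addition of base, while secondary triethylsilyl ethers are too hindered to react. This is a known selective oxidation of primary triethylsilyl ethers.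

Step 11
Reactants: 15 (2S,3S,4E,6R,7E,9R)-3,4,6,8-tetramethyl-2,9-bis(triethylsilyloxy)deca-4,7-dienal; 16 methyl 2-methyl-3-oxobutanoate
Product: 18 methyl (6S,7S,8E,10R,11E,13R)-5-hydroxy-2,7,8,10,12-pentamethyl-3-oxo-6,13-bis(triethylsilyloxy)tetradeca-8,11-dienoate (C2/C5 epimer mixture), via ketoester dianion 17 (not isolated)
Conditions: 16, NaH, THF, 0 °C; n-BuLi, 0 °C; then 15, −78 °C; aq. NH4Cl at −78 °C
Reagents that add atoms: none
Why: Aldol addition of a β-keto ester dianion, which reacts at its more basic terminal (γ) carbon and so forms C5–C6; the new C5 carbinol and the C2 centre are both erased later, so their configuration is immaterial. The cold quench is meant to forestall silyl migration from O7 to the new alkoxide.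

Step 12
Reactants: 18 methyl (6S,7S,8E,10R,11E,13R)-5-hydroxy-2,7,8,10,12-pentamethyl-3-oxo-6,13-bis(triethylsilyloxy)tetradeca-8,11-dienoate
Product: 19 methyl (6S,7S,8E,10R,11E,13R)-2,7,8,10,12-pentamethyl-3,5-dioxo-6,13-bis(triethylsilyloxy)tetradeca-8,11-dienoate
Conditions: Dess–Martin periodinane, NaHCO3, CH2Cl2, 0 °C → rt
Reagents that add atoms: none
Why: Dess–Martin oxidation of the δ-hydroxy-β-keto ester to the 3,5-diketo ester under buffered conditions that spare the silyl ethers; the product is expected as an enolised tricarbonyl, which lowers the acidity of C7–H.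

Step 13
Reactants: 19 methyl (6S,7S,8E,10R,11E,13R)-2,7,8,10,12-pentamethyl-3,5-dioxo-6,13-bis(triethylsilyloxy)tetradeca-8,11-dienoate
Product: 20 4-hydroxy-3-methyl-6-[(1S,2S,3E,5R,6E,8R)-2,3,5,7-tetramethyl-1,8-bis(triethylsilyloxy)nona-3,6-dien-1-yl]-2H-pyran-2-one
Conditions: DBU, toluene, 25 → 60 °C
Reagents that add atoms: none
Why: Base-induced cyclisation of a 3,5-diketo ester: the C6 enolate oxygen attacks the ester carbonyl (6-exo-trig lactonisation) and methanol is lost to give the aromatic 4-hydroxy-2-pyranone. Deprotonation occurs at C5 between the two ketones, so C7 should keep its configuration.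

Step 14
Reactants: 20 4-hydroxy-3-methyl-6-[(1S,2S,3E,5R,6E,8R)-2,3,5,7-tetramethyl-1,8-bis(triethylsilyloxy)nona-3,6-dien-1-yl]-2H-pyran-2-one
Product: 21 4-methoxy-3-methyl-6-[(1S,2S,3E,5R,6E,8R)-2,3,5,7-tetramethyl-1,8-bis(triethylsilyloxy)nona-3,6-dien-1-yl]-2H-pyran-2-one
Conditions: Me2SO4, K2CO3, acetone, rt
Reagents that add atoms: dimethyl sulfate, COS(=O)(=O)OC
Why: O-alkylation of the potassium salt of the vinylogous acid; under carbonate/dimethyl sulfate conditions 4-hydroxy-2-pyranones are methylated at O4 to the 4-methoxy-2-pyranone, whereas hard neutral methylating agents favour the 2-methoxy-4-pyranone isomer.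

Step 15
Reactants: 21 4-methoxy-3-methyl-6-[(1S,2S,3E,5R,6E,8R)-2,3,5,7-tetramethyl-1,8-bis(triethylsilyloxy)nona-3,6-dien-1-yl]-2H-pyran-2-one
Product: 22 6-[(1S,2S,3E,5R,6E,8R)-1,8-dihydroxy-2,3,5,7-tetramethylnona-3,6-dien-1-yl]-4-methoxy-3-methyl-2H-pyran-2-one
Conditions: HF·pyridine, pyridine, THF, 0 °C → rt
Reagents that add atoms: none
Why: Fluoride-mediated cleavage of both triethylsilyl ethers under buffered conditions that should leave the pyranone, the skipped diene and the allylic alcohol unchanged; no stereocentre is involved.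

## Compound list

1 | (R)-2,2-dimethyl-1,3-dioxolane-4-carbaldehyde | CC1(C)OC[C@@H](O1)C=O | starting material
2 | 2-(triphenylphosphoranylidene)propanal | CC(C=O)=P(c1ccccc1)(c1ccccc1)c1ccccc1 | starting material
3 | (2E)-3-[(4S)-2,2-dimethyl-1,3-dioxolan-4-yl]-2-methylprop-2-enal | CC1(C)OC[C@@H](O1)/C=C(\C)C=O | intermediate
4 | propanoyl chloride | CCC(=O)Cl | starting material
5 | methylketene (prop-1-en-1-one) | CC=C=O | intermediate (not isolated)
6 | (3R,4R)-4-[(1E)-1-[(4S)-2,2-dimethyl-1,3-dioxolan-4-yl]prop-1-en-2-yl]-3-methyloxetan-2-one | CC1(C)OC[C@@H](O1)/C=C(\C)[C@@H]2OC(=O)[C@@H]2C | intermediate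
7 | (2R,3E,5S)-5-[(4S)-2,2-dimethyl-1,3-dioxolan-4-yl]-2,4-dimethylhex-3-enoic acid | CC1(C)OC[C@@H](O1)[C@@H](C)/C(C)=C/[C@@H](C)C(=O)O | intermediate
8 | (2R,3E,5S)-5-[(4S)-2,2-dimethyl-1,3-dioxolan-4-yl]-2,4-dimethylhex-3-en-1-ol | CC1(C)OC[C@@H](O1)[C@@H](C)/C(C)=C/[C@@H](C)CO | intermediate
9 | (2R,3E,5S)-5-[(4S)-2,2-dimethyl-1,3-dioxolan-4-yl]-2,4-dimethylhex-3-enal | CC1(C)OC[C@@H](O1)[C@@H](C)/C(C)=C/[C@@H](C)C=O | intermediate
10 | 3-(triphenylphosphoranylidene)butan-2-one | CC(=O)C(C)=P(c1ccccc1)(c1ccccc1)c1ccccc1 | starting material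
11 | (3E,5R,6E,8S)-8-[(4S)-2,2-dimethyl-1,3-dioxolan-4-yl]-3,5,7-trimethylnona-3,6-dien-2-one | CC1(C)OC[C@@H](O1)[C@@H](C)/C(C)=C/[C@@H](C)/C=C(\C)C(C)=O | intermediate
12 | (2R,3E,5R,6E,8S)-8-[(4S)-2,2-dimethyl-1,3-dioxolan-4-yl]-3,5,7-trimethylnona-3,6-dien-2-ol | CC1(C)OC[C@@H](O1)[C@@H](C)/C(C)=C/[C@@H](C)/C=C(\C)[C@@H](C)O | intermediate
13 | (2S,3S,4E,6R,7E,9R)-3,4,6,8-tetramethyldeca-4,7-diene-1,2,9-triol | OC[C@@H](O)[C@@H](C)/C(C)=C/[C@@H](C)/C=C(\C)[C@@H](C)O | intermediate
14 | (2S,3S,4E,6R,7E,9R)-3,4,6,8-tetramethyl-1,2,9-tris(triethylsilyloxy)deca-4,7-diene | CC[Si](CC)(CC)OC[C@@H](O[Si](CC)(CC)CC)[C@@H](C)/C(C)=C/[C@@H](C)/C=C(\C)[C@@H](C)O[Si](CC)(CC)CC | intermediate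
15 | (2S,3S,4E,6R,7E,9R)-3,4,6,8-tetramethyl-2,9-bis(triethylsilyloxy)deca-4,7-dienal | O=C[C@@H](O[Si](CC)(CC)CC)[C@@H](C)/C(C)=C/[C@@H](C)/C=C(\C)[C@@H](C)O[Si](CC)(CC)CC | intermediate
16 | methyl 2-methyl-3-oxobutanoate | COC(=O)C(C)C(C)=O | starting material
17 | sodium lithium dianion of methyl 2-methyl-3-oxobutanoate | C=C([O-])C(C)=C([O-])OC.[Li+].[Na+] | intermediate (not isolated)
18 | methyl (6S,7S,8E,10R,11E,13R)-5-hydroxy-2,7,8,10,12-pentamethyl-3-oxo-6,13-bis(triethylsilyloxy)tetradeca-8,11-dienoate (C2/C5 epimer mixture) | COC(=O)C(C)C(=O)CC(O)[C@@H](O[Si](CC)(CC)CC)[C@@H](C)/C(C)=C/[C@@H](C)/C=C(\C)[C@@H](C)O[Si](CC)(CC)CC | intermediate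
19 | methyl (6S,7S,8E,10R,11E,13R)-2,7,8,10,12-pentamethyl-3,5-dioxo-6,13-bis(triethylsilyloxy)tetradeca-8,11-dienoate | COC(=O)C(C)C(=O)CC(=O)[C@@H](O[Si](CC)(CC)CC)[C@@H](C)/C(C)=C/[C@@H](C)/C=C(\C)[C@@H](C)O[Si](CC)(CC)CC | intermediate
20 | 4-hydroxy-3-methyl-6-[(1S,2S,3E,5R,6E,8R)-2,3,5,7-tetramethyl-1,8-bis(triethylsilyloxy)nona-3,6-dien-1-yl]-2H-pyran-2-one | Cc1c(O)cc([C@@H](O[Si](CC)(CC)CC)[C@@H](C)/C(C)=C/[C@@H](C)/C=C(\C)[C@@H](C)O[Si](CC)(CC)CC)oc1=O | intermediate
21 | 4-methoxy-3-methyl-6-[(1S,2S,3E,5R,6E,8R)-2,3,5,7-tetramethyl-1,8-bis(triethylsilyloxy)nona-3,6-dien-1-yl]-2H-pyran-2-one | COc1cc([C@@H](O[Si](CC)(CC)CC)[C@@H](C)/C(C)=C/[C@@H](C)/C=C(\C)[C@@H](C)O[Si](CC)(CC)CC)oc(=O)c1C | intermediate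
22 | 6-[(1S,2S,3E,5R,6E,8R)-1,8-dihydroxy-2,3,5,7-tetramethylnona-3,6-dien-1-yl]-4-methoxy-3-methyl-2H-pyran-2-one | COc1cc([C@@H](O)[C@@H](C)/C(C)=C/[C@@H](C)/C=C(\C)[C@@H](C)O)oc(=O)c1C | target

## Step count and least certain steps

Total step count: 15. Longest linear sequence: 15 steps (1 to 22); compounds 2, 4, 10 and 16 enter as purchased reagents.

**Step 3 (key step).** The most likely failure is loss of regiocontrol. C8 is flanked by the dioxolane, so direct SN2 substitution at C10 or addition to the lactone carbonyl may compete with the SN2' path. Partial reaction through the rotamer with C11 inside would also erode the E-geometry. Fallback, from 6 to 8: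
- Lactone 6 is reduced with LiAlH4 to (2S,3R,4E)-5-[(4S)-2,2-dimethyl-1,3-dioxolan-4-yl]-2,4-dimethylpent-4-ene-1,3-diol F1.
- The primary hydroxyl group is silylated selectively (TBSCl, imidazole) to (2S,3R,4E)-1-(tert-butyldimethylsilyloxy)-5-[(4S)-2,2-dimethyl-1,3-dioxolan-4-yl]-2,4-dimethylpent-4-en-3-ol F2.
- The allylic alcohol is acylated with picolinic acid to (2S,3R,4E)-1-(tert-butyldimethylsilyloxy)-5-[(4S)-2,2-dimethyl-1,3-dioxolan-4-yl]-2,4-dimethylpent-4-en-3-yl pyridine-2-carboxylate F3.
- MeMgBr with CuBr·SMe2 displaces the magnesium-chelated picolinate in the known anti SN2' manner of allylic picolinates, giving tert-butyl{[(2R,3E,5S)-5-[(4S)-2,2-dimethyl-1,3-dioxolan-4-yl]-2,4-dimethylhex-3-en-1-yl]oxy}dimethylsilane F4.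
- Fluoride desilylation of F4 gives alcohol 8, where the route resumes.

**Step 2.** The conjugated, α-branched enal may react too slowly, so that dimerisation of methylketene takes over. The allylic C10–O bond of the lactone may also ionise during isolation. Fallback, from 3 to 6:
- A boron-mediated Evans syn-aldol reaction of 3 with (R)-4-benzyl-3-propanoyl-1,3-oxazolidin-2-one (Bu2BOTf, iPr2NEt) gives (4R)-4-benzyl-3-[(2R,3R,4E)-5-[(4S)-2,2-dimethyl-1,3-dioxolan-4-yl]-3-hydroxy-2,4-dimethylpent-4-enoyl]-1,3-oxazolidin-2-one F5.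
- LiOH/H2O2 removes the auxiliary to give (2R,3R,4E)-5-[(4S)-2,2-dimethyl-1,3-dioxolan-4-yl]-3-hydroxy-2,4-dimethylpent-4-enoic acid F6.
- Lactonisation by carboxyl activation (PhSO2Cl, pyridine, 0 °C) proceeds with retention at C10 and returns the cis-lactone 6.

**Step 6.** The keto ylide is sluggish. Prolonged heating of the α-methyl-β,γ-unsaturated aldehyde may cause epimerisation at C11 or migration of the C9=C10 alkene into conjugation. Fallback, from 9 to 11:
- Aldehyde 9 is olefinated at room temperature with the more nucleophilic N-methoxy-N-methyl-2-(triphenylphosphoranylidene)propanamide to give (2E,4R,5E,7S)-7-[(4S)-2,2-dimethyl-1,3-dioxolan-4-yl]-N-methoxy-N,2,4,6-tetramethylocta-2,5-dienamide F7.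
- MeMgBr converts F7 into enone 11.

**Step 10.** The secondary allylic silyl ether at C14 may be cleaved along with the primary one, or the α-silyloxy aldehyde may epimerise at C7 during the amine stage. Fallback, from 14 to 15:
- The primary silyl ether of 14 is removed selectively with HF·pyridine buffered with pyridine at 0 °C to give (2S,3S,4E,6R,7E,9R)-3,4,6,8-tetramethyl-2,9-bis(triethylsilyloxy)deca-4,7-dien-1-ol F8.
- Buffered Dess–Martin oxidation of F8 gives aldehyde 15.

**Step 13.** The amidine base may enolise the C6 ketone towards C7 before the ring closes, scrambling C7. Fallback, from 15 to 20, under neutral ring-forming conditions: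
- The lithium dienolate of 2,2,5,6-tetramethyl-4H-1,3-dioxin-4-one (LDA, THF, −78 °C) adds through its 6-methyl carbon to aldehyde 15, giving 6-[(3S,4S,5E,7R,8E,10R)-2-hydroxy-4,5,7,9-tetramethyl-3,10-bis(triethylsilyloxy)undeca-5,8-dien-1-yl]-2,2,5-trimethyl-4H-1,3-dioxin-4-one F9.
- Dess–Martin oxidation gives 2,2,5-trimethyl-6-[(3S,4S,5E,7R,8E,10R)-4,5,7,9-tetramethyl-2-oxo-3,10-bis(triethylsilyloxy)undeca-5,8-dien-1-yl]-4H-1,3-dioxin-4-one F10.
- Heating in toluene at 110 °C expels acetone to give the acylketene (6S,7S,8E,10R,11E,13R)-2,7,8,10,12-pentamethyl-6,13-bis(triethylsilyloxy)tetradeca-1,8,11-triene-1,3,5-trione F11, which is trapped by the enol oxygen of the C6 ketone to give hydroxypyranone 20.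

## Further compounds

F1 | step 3 | (2S,3R,4E)-5-[(4S)-2,2-dimethyl-1,3-dioxolan-4-yl]-2,4-dimethylpent-4-ene-1,3-diol | CC1(C)OC[C@@H](O1)/C=C(\C)[C@H](O)[C@@H](C)CO
F2 | step 3 | (2S,3R,4E)-1-(tert-butyldimethylsilyloxy)-5-[(4S)-2,2-dimethyl-1,3-dioxolan-4-yl]-2,4-dimethylpent-4-en-3-ol | CC1(C)OC[C@@H](O1)/C=C(\C)[C@H](O)[C@@H](C)CO[Si](C)(C)C(C)(C)C
F3 | step 3 | (2S,3R,4E)-1-(tert-butyldimethylsilyloxy)-5-[(4S)-2,2-dimethyl-1,3-dioxolan-4-yl]-2,4-dimethylpent-4-en-3-yl pyridine-2-carboxylate | CC1(C)OC[C@@H](O1)/C=C(\C)[C@H](OC(=O)c2ccccn2)[C@@H](C)CO[Si](C)(C)C(C)(C)C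
F4 | step 3 | tert-butyl{[(2R,3E,5S)-5-[(4S)-2,2-dimethyl-1,3-dioxolan-4-yl]-2,4-dimethylhex-3-en-1-yl]oxy}dimethylsilane | CC1(C)OC[C@@H](O1)[C@@H](C)/C(C)=C/[C@@H](C)CO[Si](C)(C)C(C)(C)C
F5 | step 2 | (4R)-4-benzyl-3-[(2R,3R,4E)-5-[(4S)-2,2-dimethyl-1,3-dioxolan-4-yl]-3-hydroxy-2,4-dimethylpent-4-enoyl]-1,3-oxazolidin-2-one | CC1(C)OC[C@@H](O1)/C=C(\C)[C@H](O)[C@@H](C)C(=O)N2[C@H](Cc3ccccc3)COC2=O
F6 | step 2 | (2R,3R,4E)-5-[(4S)-2,2-dimethyl-1,3-dioxolan-4-yl]-3-hydroxy-2,4-dimethylpent-4-enoic acid | CC1(C)OC[C@@H](O1)/C=C(\C)[C@H](O)[C@@H](C)C(=O)O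
F7 | step 6 | (2E,4R,5E,7S)-7-[(4S)-2,2-dimethyl-1,3-dioxolan-4-yl]-N-methoxy-N,2,4,6-tetramethylocta-2,5-dienamide | CC1(C)OC[C@@H](O1)[C@@H](C)/C(C)=C/[C@@H](C)/C=C(\C)C(=O)N(C)OC
F8 | step 10 | (2S,3S,4E,6R,7E,9R)-3,4,6,8-tetramethyl-2,9-bis(triethylsilyloxy)deca-4,7-dien-1-ol | OC[C@@H](O[Si](CC)(CC)CC)[C@@H](C)/C(C)=C/[C@@H](C)/C=C(\C)[C@@H](C)O[Si](CC)(CC)CC
F9 | step 13 | 6-[(3S,4S,5E,7R,8E,10R)-2-hydroxy-4,5,7,9-tetramethyl-3,10-bis(triethylsilyloxy)undeca-5,8-dien-1-yl]-2,2,5-trimethyl-4H-1,3-dioxin-4-one (carbinol epimer mixture) | CC1=C(CC(O)[C@@H](O[Si](CC)(CC)CC)[C@@H](C)/C(C)=C/[C@@H](C)/C=C(\C)[C@@H](C)O[Si](CC)(CC)CC)OC(C)(C)OC1=O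
F10 | step 13 | 2,2,5-trimethyl-6-[(3S,4S,5E,7R,8E,10R)-4,5,7,9-tetramethyl-2-oxo-3,10-bis(triethylsilyloxy)undeca-5,8-dien-1-yl]-4H-1,3-dioxin-4-one | CC1=C(CC(=O)[C@@H](O[Si](CC)(CC)CC)[C@@H](C)/C(C)=C/[C@@H](C)/C=C(\C)[C@@H](C)O[Si](CC)(CC)CC)OC(C)(C)OC1=O
F11 | step 13 | (6S,7S,8E,10R,11E,13R)-2,7,8,10,12-pentamethyl-6,13-bis(triethylsilyloxy)tetradeca-1,8,11-triene-1,3,5-trione (acylketene, not isolated) | O=C=C(C)C(=O)CC(=O)[C@@H](O[Si](CC)(CC)CC)[C@@H](C)/C(C)=C/[C@@H](C)/C=C(\C)[C@@H](C)O[Si](CC)(CC)CC
A1 | alternative 1 | (3S,4S,5E,7R,8E,10R)-3,10-bis(tert-butyldimethylsilyloxy)-4,5,7,9-tetramethyl-2-(trimethylsilyloxy)undeca-1,5,8-triene | C=C(O[Si](C)(C)C)[C@@H](O[Si](C)(C)C(C)(C)C)[C@@H](C)/C(C)=C/[C@@H](C)/C=C(\C)[C@@H](C)O[Si](C)(C)C(C)(C)C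
A2 | alternative 1 | methylmalonyl dichloride (2-methylpropanedioyl dichloride) | CC(C(=O)Cl)C(=O)Cl
A3 | alternative 1 | 6-[(1S,2S,3E,5R,6E,8R)-1,8-bis(tert-butyldimethylsilyloxy)-2,3,5,7-tetramethylnona-3,6-dien-1-yl]-4-hydroxy-3-methyl-2H-pyran-2-one | Cc1c(O)cc([C@@H](O[Si](C)(C)C(C)(C)C)[C@@H](C)/C(C)=C/[C@@H](C)/C=C(\C)[C@@H](C)O[Si](C)(C)C(C)(C)C)oc1=O
A4 | alternative 2 | (2S,3S,4E)-1,2-bis(tert-butyldimethylsilyloxy)-3,4-dimethylhepta-4,6-diene | CC(C)(C)[Si](C)(C)OC[C@@H](O[Si](C)(C)C(C)(C)C)[C@@H](C)/C(C)=C/C=C
A5 | alternative 2 | ethylene | C=C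
A6 | alternative 2 | (2S,3S,4E,6S)-1,2-bis(tert-butyldimethylsilyloxy)-3,4,6-trimethylocta-4,7-diene | CC(C)(C)[Si](C)(C)OC[C@@H](O[Si](C)(C)C(C)(C)C)[C@@H](C)/C(C)=C/[C@@H](C)C=C
A7 | alternative 3 | 6-(2-bromopropanoyl)-4-methoxy-3-methyl-2H-pyran-2-one (racemic) | COc1cc(C(=O)C(C)Br)oc(=O)c1C
A8 | alternative 3 | tert-butyl{[(2R,3E,5S)-3,5-dimethyloct-3-en-6-yn-2-yl]oxy}dimethylsilane | CC#C[C@@H](C)/C=C(\C)[C@@H](C)O[Si](C)(C)C(C)(C)C
A9 | alternative 3 | chlorobis(cyclopentadienyl)[(2E,4S,5E,7R)-7-(tert-butyldimethylsilyloxy)-4,6-dimethylocta-2,5-dien-2-yl]zirconium | C/C(=C\[C@@H](C)/C=C(\C)[C@@H](C)O[Si](C)(C)C(C)(C)C)[Zr](Cl)(C1C=CC=C1)C1C=CC=C1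
A10 | alternative 3 | 6-[(2S,3E,5R,6E,8R)-8-(tert-butyldimethylsilyloxy)-2,3,5,7-tetramethylnona-3,6-dienoyl]-4-methoxy-3-methyl-2H-pyran-2-one | COc1cc(C(=O)[C@@H](C)/C(C)=C/[C@@H](C)/C=C(\C)[C@@H](C)O[Si](C)(C)C(C)(C)C)oc(=O)c1C
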